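**Retrosynthetic overview**
- Last step: thiolate O-demethylation of the ring B methyl ether. Before it, an aromatic Claisen rearrangement of a 7-O-prenyl flavan places the 1,1-dimethylallyl group at C6 and frees the 7-OH.
- Ring C (formed last): intramolecular palladium-catalysed aryl C–O coupling of an (S)-1,3-diarylpropan-1-ol onto an aryl chloride, with retention at C2. The carbinol comes from CBS reduction of the ketone.
- Key C–C bond, C4–C4a: a palladium homoenolate (the β-palladated aryl ketone from ring opening of a 1-arylcyclopropanol) is arylated by the ring A bromide 1-bromo-2-chloro-4-(prenyloxy)benzene.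
- Cyclopropanol from Kulinkovich reaction of the ring B methyl ester; prenyl by Stille coupling at the bromide; the 2,2-dimethylchromene ring (formed first) by propargyl ether Claisen/6π-electrocyclisation on 6-bromovanillin.
- Ring order: chromene pyran ring on ring B, then ring C; both benzene rings are bought.

Assumption: the target is the (2S)-flavan encoded by the SMILES; 6-bromovanillin, 4-bromo-3-chlorophenol, 3-chloro-3-methylbut-1-yne, prenyl bromide and tributyl(prenyl)stannane are bought.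

**Step 1**
Reactants: 1 6-bromovanillin (2-bromo-4-hydroxy-5-methoxybenzaldehyde)
Product: 3 5-bromo-8-methoxy-2,2-dimethyl-2H-chromene-6-carbaldehyde, via aryl propargyl ether 2 (not isolated)
Conditions: K2CO3, KI (cat.), CuI (cat.), acetone, 56 °C; filter, evaporate; then PhNEt2, 190 °C
Reagents that add atoms: 3-chloro-3-methylbut-1-yne, C#CC(C)(C)Cl
Why: O-propargylation of the only phenol is followed by aryl propargyl ether Claisen rearrangement, 1,5-H shift and 6π-oxa-electrocyclisation, and because the other ortho position of the ether oxygen carries OMe the chromene can only close onto the carbon next to the bromine.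

**Step 2**
Reactants: 3 5-bromo-8-methoxy-2,2-dimethyl-2H-chromene-6-carbaldehyde
Product: 4 methyl 5-bromo-8-methoxy-2,2-dimethyl-2H-chromene-6-carboxylate
Conditions: 1,4-dimethyl-1,2,4-triazolium iodide (5 mol %), DBU, 3,3',5,5'-tetra-tert-butyldiphenoquinone (1.1 equiv), MeOH/THF, rt
Reagents that add atoms: methanol, CO
Why: NHC-catalysed oxidative esterification, in which the Breslow intermediate is oxidised by the diphenoquinone to an acyl azolium that methanol intercepts, leaves the chromene alkene and the aryl bromide untouched.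

**Step 3**
Reactants: 4 methyl 5-bromo-8-methoxy-2,2-dimethyl-2H-chromene-6-carboxylate
Product: 5 methyl 8-methoxy-2,2-dimethyl-5-(3-methylbut-2-en-1-yl)-2H-chromene-6-carboxylate
Conditions: Pd(PPh3)4 (5 mol %), DMF, 100 °C
Reagents that add atoms: tributyl(3-methylbut-2-en-1-yl)stannane, CCCC[Sn](CCCC)(CCCC)CC=C(C)C
Why: Stille cross-coupling, in which reductive elimination from the prenyl–palladium intermediate at its unsubstituted terminus gives the linear prenyl arene under neutral conditions that spare the ester.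

**Step 4**
Reactants: 5 methyl 8-methoxy-2,2-dimethyl-5-(3-methylbut-2-en-1-yl)-2H-chromene-6-carboxylate
Product: 6 1-[8-methoxy-2,2-dimethyl-5-(3-methylbut-2-en-1-yl)-2H-chromen-6-yl]cyclopropan-1-ol
Conditions: EtMgBr (3 equiv, slow addition), Ti(OiPr)4 (0.5 equiv), THF, 0 °C to rt; aq. NH4Cl
Reagents that add atoms: ethylmagnesium bromide, CC[Mg]Br
Why: Kulinkovich cyclopropanation, in which the titanacyclopropane made from two ethyl groups adds twice to the ester carbonyl as a 1,2-dicarbanion, while the trisubstituted and cis-disubstituted alkenes are too hindered for ligand exchange.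

**Step 5**
Reactants: 7 4-bromo-3-chlorophenol
Product: 8 1-bromo-2-chloro-4-[(3-methylbut-2-en-1-yl)oxy]benzene
Conditions: K2CO3, acetone, 56 °C
Reagents that add atoms: 1-bromo-3-methylbut-2-ene (prenyl bromide), CC(C)=CCBr
Why: Williamson ether synthesis by SN2 at the primary allylic bromide gives the linear O-prenyl ether, which serves as protecting group now and as Claisen precursor later.

**Step 6 (key step)**
Reactants: 6 1-[8-methoxy-2,2-dimethyl-5-(3-methylbut-2-en-1-yl)-2H-chromen-6-yl]cyclopropan-1-ol; 8 1-bromo-2-chloro-4-[(3-methylbut-2-en-1-yl)oxy]benzene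
Product: 9 3-{2-chloro-4-[(3-methylbut-2-en-1-yl)oxy]phenyl}-1-[8-methoxy-2,2-dimethyl-5-(3-methylbut-2-en-1-yl)-2H-chromen-6-yl]propan-1-one
Conditions: Pd(OAc)2 (5 mol %), XPhos (10 mol %), Cs2CO3 (2 equiv), toluene, 80 °C
Reagents that add atoms: none
Why: Palladium homoenolate cross-coupling (cyclopropanol ring-opening arylation), in which oxidative addition into C–Br (faster than C–Cl), alkoxide exchange and β-carbon elimination give a β-palladated ketone whose C(sp3)–C(sp2) reductive elimination, favoured over β-hydride elimination by the bulky biarylphosphine, joins the normally electrophilic ketone β-carbon (C4) to the aryl halide carbon (C4a).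

**Step 7**
Reactants: 9 3-{2-chloro-4-[(3-methylbut-2-en-1-yl)oxy]phenyl}-1-[8-methoxy-2,2-dimethyl-5-(3-methylbut-2-en-1-yl)-2H-chromen-6-yl]propan-1-one
Product: 10 (1S)-3-{2-chloro-4-[(3-methylbut-2-en-1-yl)oxy]phenyl}-1-[8-methoxy-2,2-dimethyl-5-(3-methylbut-2-en-1-yl)-2H-chromen-6-yl]propan-1-ol
Conditions: (R)-2-methyl-CBS-oxazaborolidine (20 mol %), BH3·SMe2 (0.7 equiv, slow addition), THF, −20 °C; aq. NH4Cl
Reagents that add atoms: none
Why: Corey–Bakshi–Shibata reduction with the (R)-catalyst treats the aryl group as the large substituent and delivers hydride to give the (S)-carbinol (the sense that turns acetophenone into (S)-1-phenylethanol), and at −20 °C the catalysed carbonyl reduction is far faster than hydroboration of the hindered alkenes.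

**Step 8**
Reactants: 10 (1S)-3-{2-chloro-4-[(3-methylbut-2-en-1-yl)oxy]phenyl}-1-[8-methoxy-2,2-dimethyl-5-(3-methylbut-2-en-1-yl)-2H-chromen-6-yl]propan-1-ol
Product: 11 (2S)-2-[8-methoxy-2,2-dimethyl-5-(3-methylbut-2-en-1-yl)-2H-chromen-6-yl]-7-[(3-methylbut-2-en-1-yl)oxy]-3,4-dihydro-2H-chromene
Conditions: Pd(OAc)2 (5 mol %), tBuXPhos (7 mol %), Cs2CO3 (1.5 equiv), toluene, 90 °C
Reagents that add atoms: none
Why: Palladium-catalysed intramolecular aryl C–O coupling (Buchwald–Hartwig etherification) forms the O1–C8a bond at the aryl chloride carbon, so the carbinol stereocentre is not touched and the S configuration is retained, with the bulky di-tert-butylphosphine favouring C–O reductive elimination over β-hydride elimination.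

**Step 9**
Reactants: 11 (2S)-2-[8-methoxy-2,2-dimethyl-5-(3-methylbut-2-en-1-yl)-2H-chromen-6-yl]-7-[(3-methylbut-2-en-1-yl)oxy]-3,4-dihydro-2H-chromene
Product: 12 (2S)-2-[8-methoxy-2,2-dimethyl-5-(3-methylbut-2-en-1-yl)-2H-chromen-6-yl]-6-(2-methylbut-3-en-2-yl)-3,4-dihydro-2H-chromen-7-ol
Conditions: PhNEt2, 190 °C, sealed tube, 2–3 h
Reagents that add atoms: none
Why: Aromatic Claisen rearrangement delivers the prenyl unit with allylic inversion as a 1,1-dimethylallyl group to C6, the ortho position that is para to the ring oxygen and not flanked by two oxygens, and tautomerisation frees the 7-OH.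

**Step 10**
Reactants: 12 (2S)-2-[8-methoxy-2,2-dimethyl-5-(3-methylbut-2-en-1-yl)-2H-chromen-6-yl]-6-(2-methylbut-3-en-2-yl)-3,4-dihydro-2H-chromen-7-ol
Product: 13 Kazinol H, (2S)-2-[8-hydroxy-2,2-dimethyl-5-(3-methylbut-2-en-1-yl)-2H-chromen-6-yl]-6-(2-methylbut-3-en-2-yl)-3,4-dihydro-2H-chromen-7-ol
Conditions: NaSEt (5 equiv), DMF, 120 °C, argon; then 1 M HCl
Reagents that add atoms: none
Why: Nucleophilic O-demethylation by SN2 attack of thiolate on the only methyl aryl ether works without acid or Lewis acid, so the prenyl, 1,1-dimethylallyl and chromene alkenes and the C2 stereocentre are left alone.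

**Compound list**
1 | 6-bromovanillin (2-bromo-4-hydroxy-5-methoxybenzaldehyde) | COc1cc(C=O)c(Br)cc1O | starting material
2 | 2-bromo-5-methoxy-4-[(2-methylbut-3-yn-2-yl)oxy]benzaldehyde | COc1cc(C=O)c(Br)cc1OC(C)(C)C#C | intermediate
3 | 5-bromo-8-methoxy-2,2-dimethyl-2H-chromene-6-carbaldehyde | COc1cc(C=O)c(Br)c2C=CC(C)(C)Oc12 | intermediate
4 | methyl 5-bromo-8-methoxy-2,2-dimethyl-2H-chromene-6-carboxylate | COC(=O)c1cc(OC)c2OC(C)(C)C=Cc2c1Br | intermediate
5 | methyl 8-methoxy-2,2-dimethyl-5-(3-methylbut-2-en-1-yl)-2H-chromene-6-carboxylate | COC(=O)c1cc(OC)c2OC(C)(C)C=Cc2c1CC=C(C)C | intermediate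
6 | 1-[8-methoxy-2,2-dimethyl-5-(3-methylbut-2-en-1-yl)-2H-chromen-6-yl]cyclopropan-1-ol | OC1(CC1)c1cc(OC)c2OC(C)(C)C=Cc2c1CC=C(C)C | intermediate
7 | 4-bromo-3-chlorophenol | Oc1ccc(Br)c(Cl)c1 | starting material
8 | 1-bromo-2-chloro-4-[(3-methylbut-2-en-1-yl)oxy]benzene | CC(C)=CCOc1ccc(Br)c(Cl)c1 | intermediate
9 | 3-{2-chloro-4-[(3-methylbut-2-en-1-yl)oxy]phenyl}-1-[8-methoxy-2,2-dimethyl-5-(3-methylbut-2-en-1-yl)-2H-chromen-6-yl]propan-1-one | CC(C)=CCOc1ccc(CCC(=O)c2cc(OC)c3OC(C)(C)C=Cc3c2CC=C(C)C)c(Cl)c1 | intermediate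
10 | (1S)-3-{2-chloro-4-[(3-methylbut-2-en-1-yl)oxy]phenyl}-1-[8-methoxy-2,2-dimethyl-5-(3-methylbut-2-en-1-yl)-2H-chromen-6-yl]propan-1-ol | CC(C)=CCOc1ccc(CC[C@H](O)c2cc(OC)c3OC(C)(C)C=Cc3c2CC=C(C)C)c(Cl)c1 | intermediate
11 | (2S)-2-[8-methoxy-2,2-dimethyl-5-(3-methylbut-2-en-1-yl)-2H-chromen-6-yl]-7-[(3-methylbut-2-en-1-yl)oxy]-3,4-dihydro-2H-chromene | CC(C)=CCOc1ccc2c(c1)O[C@H](c1cc(OC)c3OC(C)(C)C=Cc3c1CC=C(C)C)CC2 | intermediate
12 | (2S)-2-[8-methoxy-2,2-dimethyl-5-(3-methylbut-2-en-1-yl)-2H-chromen-6-yl]-6-(2-methylbut-3-en-2-yl)-3,4-dihydro-2H-chromen-7-ol | C=CC(C)(C)c1cc2c(cc1O)O[C@H](c1cc(OC)c3OC(C)(C)C=Cc3c1CC=C(C)C)CC2 | intermediate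
13 | Kazinol H | C=CC(C)(C)c1cc2c(cc1O)O[C@H](c1cc(O)c3c(c1CC=C(C)C)C=CC(C)(C)O3)CC2 | target

**Step count**
Total: 10 steps. Longest linear sequence: 9 steps from 6-bromovanillin (steps 1–4 and 6–10); step 5 is a one-step side branch.

**Three steps most likely to fail, with fallbacks**

Step 6 (key coupling). The risks are β-hydride elimination of the palladium homoenolate to the enone and simple protonation to the ethyl ketone. The fallback keeps the same C4–C4a bond but makes it by a nickel cross-electrophile route and sets out from 6. Pd(OAc)2, pyridine and O2 in toluene at 80 °C open the cyclopropanol oxidatively to the aryl vinyl ketone F1. NiCl2(dme)/neocuproine with Mn powder and Et3SiCl in DMF then couples F1 with bromide 8 at the β-carbon through a 1-siloxyallylnickel species (a homoenolate equivalent made by reduction), giving the triethylsilyl enol ether F2. Dilute HCl in THF hydrolyses F2, and the route is rejoined at ketone 9.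

Step 8 (C–O ring closure). The secondary benzylic palladium alkoxide may undergo β-hydride elimination, returning ketone and dechlorinated arene. The fallback closes ring C at the sp3 carbon and sets out from 9. Reduction with the (S)-configured CBS catalyst gives the (R)-alcohol F3. Miyaura borylation of the aryl chloride (Pd2(dba)3, XPhos, B2pin2, KOAc, dioxane, 100 °C; the weak base does not trigger etherification) gives the pinacol boronate F4. NaBO3·4H2O in THF/water oxidises F4 to the phenol F5. Mitsunobu cyclisation (PPh3, DIAD, THF, 0 °C) displaces the carbinol oxygen with inversion and rejoins the route at 11; some loss of ee is possible because the carbinol is para-alkoxybenzylic.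

Step 9 (Claisen). The risks are a share of the C8 isomer and further thermal reaction of the ortho-(1,1-dimethylallyl)phenol. The fallback installs the group on the ring A fragment before coupling and sets out from 8. Heating 8 in PhNEt2 at 190 °C gives the bromochlorophenol F6; here the other ortho position is flanked by the chlorine-bearing carbon and should be too crowded for the new quaternary carbon. MOMCl and iPr2NEt give the MOM ether F7. F7 is carried with cyclopropanol 6 through the conditions of steps 6, 7 and 8 to the ketone F8, the (S)-alcohol F9 and the MOM-protected flavan F10; the terminal alkene is a possible Heck acceptor and the coupling should be stopped at full conversion. PPTS in MeOH at 50 °C removes the MOM group and the route is rejoined at 12.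

**Further compounds**
F1 | step 6 | 1-[8-methoxy-2,2-dimethyl-5-(3-methylbut-2-en-1-yl)-2H-chromen-6-yl]prop-2-en-1-one | C=CC(=O)c1cc(OC)c2OC(C)(C)C=Cc2c1CC=C(C)C
F2 | step 6 | [(3-{2-chloro-4-[(3-methylbut-2-en-1-yl)oxy]phenyl}-1-[8-methoxy-2,2-dimethyl-5-(3-methylbut-2-en-1-yl)-2H-chromen-6-yl]prop-1-en-1-yl)oxy]triethylsilane | CC[Si](CC)(CC)OC(=CCc1ccc(OCC=C(C)C)cc1Cl)c1cc(OC)c2OC(C)(C)C=Cc2c1CC=C(C)C
F3 | step 8 | (1R)-3-{2-chloro-4-[(3-methylbut-2-en-1-yl)oxy]phenyl}-1-[8-methoxy-2,2-dimethyl-5-(3-methylbut-2-en-1-yl)-2H-chromen-6-yl]propan-1-ol | CC(C)=CCOc1ccc(CC[C@@H](O)c2cc(OC)c3OC(C)(C)C=Cc3c2CC=C(C)C)c(Cl)c1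
F4 | step 8 | (1R)-1-[8-methoxy-2,2-dimethyl-5-(3-methylbut-2-en-1-yl)-2H-chromen-6-yl]-3-{4-[(3-methylbut-2-en-1-yl)oxy]-2-(4,4,5,5-tetramethyl-1,3,2-dioxaborolan-2-yl)phenyl}propan-1-ol | CC(C)=CCOc1ccc(CC[C@@H](O)c2cc(OC)c3OC(C)(C)C=Cc3c2CC=C(C)C)c(c1)B1OC(C)(C)C(C)(C)O1
F5 | step 8 | 2-{(3R)-3-hydroxy-3-[8-methoxy-2,2-dimethyl-5-(3-methylbut-2-en-1-yl)-2H-chromen-6-yl]propyl}-5-[(3-methylbut-2-en-1-yl)oxy]phenol | CC(C)=CCOc1ccc(CC[C@@H](O)c2cc(OC)c3OC(C)(C)C=Cc3c2CC=C(C)C)c(O)c1
F6 | step 9 | 4-bromo-5-chloro-2-(2-methylbut-3-en-2-yl)phenol | C=CC(C)(C)c1cc(Br)c(Cl)cc1O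
F7 | step 9 | 1-bromo-2-chloro-4-(methoxymethoxy)-5-(2-methylbut-3-en-2-yl)benzene | C=CC(C)(C)c1cc(Br)c(Cl)cc1OCOC
F8 | step 9 | 3-[2-chloro-4-(methoxymethoxy)-5-(2-methylbut-3-en-2-yl)phenyl]-1-[8-methoxy-2,2-dimethyl-5-(3-methylbut-2-en-1-yl)-2H-chromen-6-yl]propan-1-one | C=CC(C)(C)c1cc(CCC(=O)c2cc(OC)c3OC(C)(C)C=Cc3c2CC=C(C)C)c(Cl)cc1OCOC
F9 | step 9 | (1S)-3-[2-chloro-4-(methoxymethoxy)-5-(2-methylbut-3-en-2-yl)phenyl]-1-[8-methoxy-2,2-dimethyl-5-(3-methylbut-2-en-1-yl)-2H-chromen-6-yl]propan-1-ol | C=CC(C)(C)c1cc(CC[C@H](O)c2cc(OC)c3OC(C)(C)C=Cc3c2CC=C(C)C)c(Cl)cc1OCOC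
F10 | step 9 | (2S)-2-[8-methoxy-2,2-dimethyl-5-(3-methylbut-2-en-1-yl)-2H-chromen-6-yl]-7-(methoxymethoxy)-6-(2-methylbut-3-en-2-yl)-3,4-dihydro-2H-chromene | C=CC(C)(C)c1cc2c(cc1OCOC)O[C@H](c1cc(OC)c3OC(C)(C)C=Cc3c1CC=C(C)C)CC2
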